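## Retrosynthetic overview
1. Irisjaponin A 24 comes from its 5,7-di-O-benzyl ether 23 by hydrogenolysis in the last step.
2. Ring C (the pyranone, the only ring built) closes under acid from β-keto acetal 20. Only the oxygen that becomes O-1 carries an acid-labile MOM group, which fixes 6-OMe over 8-OMe.
3. Acetal 20 comes from chalcone 19 by a Tl(III)-mediated oxidative 1,2-shift of the B-ring aryl group.
4. Chalcone 19 comes from acetophenone 17 and aldehyde 6 by a Claisen–Schmidt aldol condensation, the key C–C bond.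
5. 17 derives from methyl 4-O-methylgallate 7, and 6 derives from 2,3,4-trimethoxybenzaldehyde 1. Rings A and B are both bought.

Assumption: the target SMILES has no stereocentre and no stereogenic double bond, so it is achiral and needs no enantiocontrol. The racemic centres in 18, 20, 21 and 22 are erased before the end.

## Route

**Step 1**
Reactants: 1 2,3,4-trimethoxybenzaldehyde
Product: 3 2,3,4-trimethoxyphenol, via aryl formate 2 (not isolated)
Conditions: mCPBA (1.3 equiv), CH2Cl2, 0 °C to rt; aq NaHCO3 wash; then K2CO3 (0.2 equiv), MeOH, rt, N2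
Reagents that add atoms: mCPBA, O=C(OO)c1cccc(Cl)c1
Why: In this Baeyer–Villiger (Dakin-type) oxidation the aryl group, activated by ortho- and para-methoxy groups, migrates to oxygen, and the labile formate is then methanolysed.

**Step 2**
Reactants: 3 2,3,4-trimethoxyphenol
Product: 4 1,2,3,4-tetramethoxybenzene
Conditions: MeI (1.5 equiv), K2CO3 (2 equiv), acetone, reflux
Reagents that add atoms: iodomethane, CI
Why: This is a Williamson ether synthesis on the only free phenol, with no competing nucleophile.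

**Step 3**
Reactants: 4 1,2,3,4-tetramethoxybenzene
Product: 6 2,3,4,5-tetramethoxybenzaldehyde, via iminium salt 5 (not isolated)
Conditions: POCl3 (2 equiv), DMF, 0 to 80 °C; then ice–H2O
Reagents that add atoms: DMF, CN(C)C=O; water, O
Why: In this Vilsmeier–Haack formylation the two free positions are equivalent by symmetry and each is ortho and para to a methoxy group, so one aldehyde forms.

**Step 4**
Reactants: 7 methyl 3,5-dihydroxy-4-methoxybenzoate
Product: 8 methyl 3,5-bis(benzyloxy)-4-methoxybenzoate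
Conditions: BnBr (2.3 equiv), K2CO3 (3 equiv), DMF, 60 °C
Reagents that add atoms: benzyl bromide, BrCc1ccccc1
Why: Williamson O-benzylation of two equivalent phenols installs groups that survive base, organolithium, Tl(III) and dilute acid.

**Step 5**
Reactants: 8 methyl 3,5-bis(benzyloxy)-4-methoxybenzoate
Product: 9 [3,5-bis(benzyloxy)-4-methoxyphenyl]methanol
Conditions: LiAlH4 (1 equiv), THF, 0 °C to rt; aqueous work-up
Reagents that add atoms: none
Why: Hydride reduction takes the ester to the primary alcohol, and aryl ethers are inert to LiAlH4.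

**Step 6**
Reactants: 9 [3,5-bis(benzyloxy)-4-methoxyphenyl]methanol
Product: 10 3,5-bis(benzyloxy)-4-methoxybenzaldehyde
Conditions: activated MnO2 (10 equiv), CH2Cl2, rt
Reagents that add atoms: none
Why: MnO2 oxidises benzylic alcohols selectively and stops cleanly at the aldehyde.

**Step 7**
Reactants: 10 3,5-bis(benzyloxy)-4-methoxybenzaldehyde
Product: 12 3,5-bis(benzyloxy)-4-methoxyphenol, via aryl formate 11 (not isolated)
Conditions: mCPBA (1.5 equiv), CH2Cl2, rt to reflux; aq NaHCO3 wash; then K2CO3 (0.2 equiv), MeOH, rt, N2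
Reagents that add atoms: mCPBA, O=C(OO)c1cccc(Cl)c1
Why: Baeyer–Villiger oxidation of the trialkoxybenzaldehyde proceeds by aryl migration, and the formate shields the electron-rich phenol from the peracid until methanolysis.

**Step 8**
Reactants: 12 3,5-bis(benzyloxy)-4-methoxyphenol
Product: 13 1,3-bis(benzyloxy)-2-methoxy-5-(methoxymethoxy)benzene
Conditions: MOMCl (1.5 equiv), K2CO3 (2.5 equiv), DMF, 0 °C to rt
Reagents that add atoms: chloromethyl methyl ether, COCCl
Why: Williamson-type O-alkylation marks the future O-1 oxygen with an acid-labile acetal that is orthogonal to the benzyl ethers.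

**Step 9**
Reactants: 13 1,3-bis(benzyloxy)-2-methoxy-5-(methoxymethoxy)benzene
Product: 14 1,3-bis(benzyloxy)-4-bromo-2-methoxy-5-(methoxymethoxy)benzene
Conditions: NBS (1.0 equiv), MeCN, −20 to 0 °C, dark
Reagents that add atoms: N-bromosuccinimide, O=C1CCC(=O)N1Br
Why: In this electrophilic aromatic bromination the two free positions of the tetraalkoxy ring are equivalent, the medium stays neutral so MOM survives, and the first bromine slows a second attack.

**Step 10**
Reactants: 14 1,3-bis(benzyloxy)-4-bromo-2-methoxy-5-(methoxymethoxy)benzene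
Product: 17 1-[2,4-bis(benzyloxy)-3-methoxy-6-(methoxymethoxy)phenyl]ethan-1-one, via aryllithium 15 (not isolated), via tetrahedral lithium adduct 16 (not isolated)
Conditions: n-BuLi (1.05 equiv), THF, −78 °C, 15 min; MeC(O)N(OMe)Me (1.5 equiv), −78 to 0 °C; aq NH4Cl
Reagents that add atoms: N-methoxy-N-methylacetamide, CC(=O)N(C)OC
Why: Bromine–lithium exchange at −78 °C outruns benzylic deprotonation, and in the Weinreb ketone synthesis the chelated adduct prevents over-addition.

**Step 11**
Reactants: 17 1-[2,4-bis(benzyloxy)-3-methoxy-6-(methoxymethoxy)phenyl]ethan-1-one; 6 2,3,4,5-tetramethoxybenzaldehyde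
Product: 19 (E)-1-[2,4-bis(benzyloxy)-3-methoxy-6-(methoxymethoxy)phenyl]-3-(2,3,4,5-tetramethoxyphenyl)prop-2-en-1-one, via aldol adduct 18 (not isolated)
Conditions: KOH (10 equiv), EtOH–THF 4:1, rt to 40 °C, 24–48 h
Reagents that add atoms: none
Why: In this Claisen–Schmidt crossed aldol condensation only the ketone can enolise and only the aldehyde accepts, E1cB dehydration gives the conjugated E-enone, and the MOM group blocks flavanone formation.

**Step 12**
Reactants: 19 (E)-chalcone
Product: 20 rac-1-[2,4-bis(benzyloxy)-3-methoxy-6-(methoxymethoxy)phenyl]-3,3-dimethoxy-2-(2,3,4,5-tetramethoxyphenyl)propan-1-one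
Conditions: Tl(NO3)3·3H2O (1.2 equiv), MeOH–HC(OMe)3 1:1, rt; filter; aq NaHCO3
Reagents that add atoms: methanol, CO
Why: In the Tl(III) oxidative rearrangement of chalcones, oxythallation is followed by a 1,2-shift of the aryl group bearing ortho- and para-methoxy donors, which leaves the old β-carbon as a dimethyl acetal and a racemic α-centre that step 13 erases.

**Step 13**
Reactants: 20 rac-β-keto acetal
Product: 23 5,7-bis(benzyloxy)-6-methoxy-3-(2,3,4,5-tetramethoxyphenyl)-4H-chromen-4-one, via free phenol 21 (not isolated), via 2-methoxyisoflavanone 22 (not isolated)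
Conditions: conc. aq HCl (10% v/v) in MeOH–THF, 55 °C, 2–3 h
Reagents that add atoms: none
Why: Acid-catalysed acetal exchange removes MOM far faster than benzyl, so only the phenol next to the ring C–H attacks the acetal (transacetalisation), and loss of methanol gives the 6-methoxy chromone.

**Step 14**
Reactants: 23 5,7-bis(benzyloxy)-6-methoxy-3-(2,3,4,5-tetramethoxyphenyl)-4H-chromen-4-one
Product: 24 Irisjaponin A, 5,7-dihydroxy-6-methoxy-3-(2,3,4,5-tetramethoxyphenyl)-4H-chromen-4-one
Conditions: H2 (1 atm), 10% Pd/C, EtOAc–MeOH, rt, stop after 2 equiv H2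
Reagents that add atoms: none
Why: Catalytic hydrogenolysis cleaves the O-benzyl ethers faster than it reduces the chromone C2=C3 bond and leaves all five methyl ethers untouched.

## Compound list
1 | 2,3,4-trimethoxybenzaldehyde | COc1ccc(C=O)c(OC)c1OC | starting material
2 | 2,3,4-trimethoxyphenyl formate (not isolated) | COc1ccc(OC=O)c(OC)c1OC | intermediate
3 | 2,3,4-trimethoxyphenol | COc1ccc(O)c(OC)c1OC | intermediate
4 | 1,2,3,4-tetramethoxybenzene | COc1ccc(OC)c(OC)c1OC | intermediate
5 | N,N-dimethyl-(2,3,4,5-tetramethoxybenzylidene)iminium chloride (not isolated) | COc1cc(C=[N+](C)C)c(OC)c(OC)c1OC.[Cl-] | intermediate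
6 | 2,3,4,5-tetramethoxybenzaldehyde | COc1cc(C=O)c(OC)c(OC)c1OC | intermediate
7 | methyl 3,5-dihydroxy-4-methoxybenzoate (methyl 4-O-methylgallate) | COC(=O)c1cc(O)c(OC)c(O)c1 | starting material
8 | methyl 3,5-bis(benzyloxy)-4-methoxybenzoate | COC(=O)c1cc(OCc2ccccc2)c(OC)c(OCc2ccccc2)c1 | intermediate
9 | [3,5-bis(benzyloxy)-4-methoxyphenyl]methanol | OCc1cc(OCc2ccccc2)c(OC)c(OCc2ccccc2)c1 | intermediate
10 | 3,5-bis(benzyloxy)-4-methoxybenzaldehyde | O=Cc1cc(OCc2ccccc2)c(OC)c(OCc2ccccc2)c1 | intermediate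
11 | 3,5-bis(benzyloxy)-4-methoxyphenyl formate (not isolated) | O=COc1cc(OCc2ccccc2)c(OC)c(OCc2ccccc2)c1 | intermediate
12 | 3,5-bis(benzyloxy)-4-methoxyphenol | Oc1cc(OCc2ccccc2)c(OC)c(OCc2ccccc2)c1 | intermediate
13 | 1,3-bis(benzyloxy)-2-methoxy-5-(methoxymethoxy)benzene | COCOc1cc(OCc2ccccc2)c(OC)c(OCc2ccccc2)c1 | intermediate
14 | 1,3-bis(benzyloxy)-4-bromo-2-methoxy-5-(methoxymethoxy)benzene | COCOc1cc(OCc2ccccc2)c(OC)c(OCc2ccccc2)c1Br | intermediate
15 | [2,4-bis(benzyloxy)-3-methoxy-6-(methoxymethoxy)phenyl]lithium (not isolated) | [Li]c1c(OCOC)cc(OCc2ccccc2)c(OC)c1OCc1ccccc1 | intermediate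
16 | lithium 1-[2,4-bis(benzyloxy)-3-methoxy-6-(methoxymethoxy)phenyl]-1-[methoxy(methyl)amino]ethan-1-olate (not isolated) | CC([O-])(N(C)OC)c1c(OCOC)cc(OCc2ccccc2)c(OC)c1OCc1ccccc1.[Li+] | intermediate
17 | 1-[2,4-bis(benzyloxy)-3-methoxy-6-(methoxymethoxy)phenyl]ethan-1-one | COCOc1cc(OCc2ccccc2)c(OC)c(OCc2ccccc2)c1C(C)=O | intermediate
18 | rac-1-[2,4-bis(benzyloxy)-3-methoxy-6-(methoxymethoxy)phenyl]-3-hydroxy-3-(2,3,4,5-tetramethoxyphenyl)propan-1-one (not isolated) | COCOc1cc(OCc2ccccc2)c(OC)c(OCc2ccccc2)c1C(=O)CC(O)c1cc(OC)c(OC)c(OC)c1OC | intermediate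
19 | (E)-1-[2,4-bis(benzyloxy)-3-methoxy-6-(methoxymethoxy)phenyl]-3-(2,3,4,5-tetramethoxyphenyl)prop-2-en-1-one | COCOc1cc(OCc2ccccc2)c(OC)c(OCc2ccccc2)c1C(=O)/C=C/c1cc(OC)c(OC)c(OC)c1OC | intermediate
20 | rac-1-[2,4-bis(benzyloxy)-3-methoxy-6-(methoxymethoxy)phenyl]-3,3-dimethoxy-2-(2,3,4,5-tetramethoxyphenyl)propan-1-one | COCOc1cc(OCc2ccccc2)c(OC)c(OCc2ccccc2)c1C(=O)C(C(OC)OC)c1cc(OC)c(OC)c(OC)c1OC | intermediate
21 | rac-1-[2,4-bis(benzyloxy)-6-hydroxy-3-methoxyphenyl]-3,3-dimethoxy-2-(2,3,4,5-tetramethoxyphenyl)propan-1-one (not isolated) | COc1c(OCc2ccccc2)cc(O)c(C(=O)C(C(OC)OC)c2cc(OC)c(OC)c(OC)c2OC)c1OCc1ccccc1 | intermediate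
22 | 5,7-bis(benzyloxy)-2,6-dimethoxy-3-(2,3,4,5-tetramethoxyphenyl)chroman-4-one, mixture of racemic diastereomers (not isolated) | COC1Oc2cc(OCc3ccccc3)c(OC)c(OCc3ccccc3)c2C(=O)C1c1cc(OC)c(OC)c(OC)c1OC | intermediate
23 | 5,7-bis(benzyloxy)-6-methoxy-3-(2,3,4,5-tetramethoxyphenyl)-4H-chromen-4-one | COc1cc(-c2coc3cc(OCc4ccccc4)c(OC)c(OCc4ccccc4)c3c2=O)c(OC)c(OC)c1OC | intermediate
24 | Irisjaponin A, 5,7-dihydroxy-6-methoxy-3-(2,3,4,5-tetramethoxyphenyl)-4H-chromen-4-one (achiral) | COc1cc(-c2coc3cc(O)c(OC)c(O)c3c2=O)c(OC)c(OC)c1OC | target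

## Summary
Total step count: 14.
Longest linear sequence: 11 steps (7 to 24, steps 4–14). Steps 1–3 form the convergent branch to aldehyde 6.

## Steps most likely to fail

**Step 12 (Tl(III) aryl shift).** Tl(III) may over-oxidise the two very electron-rich rings, and the acid formed may strip MOM early. The fallback sets out from chalcone 19 and comes back at isoflavone 23.
- Weitz–Scheffer epoxidation (30% H2O2, NaOH, MeOH–THF, 0 °C) gives the racemic trans-epoxy ketone F1.
- BF3·OEt2 in CH2Cl2 at −20 to 0 °C opens F1 at the benzylic carbon stabilised by the tetramethoxyphenyl group. A 1,2-acyl shift then gives the α-formyl deoxybenzoin F2, largely as its enol.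
- F2 has the same carbon skeleton as 20. Under the HCl/MeOH conditions of step 13 it loses MOM and cyclodehydrates to 23.

**Step 10 (acylation of the hindered aryllithium).** The doubly ortho-substituted aryllithium may deprotonate the Weinreb amide and return 13, or it may metalate a benzylic CH2 if warmed. The fallback sets out from bromide 14 and comes back at ketone 17.
- The same exchange at −78 °C gives 15, which is trapped with the much more electrophilic acetaldehyde to give the racemic 1-arylethanol F3.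
- Dess–Martin periodinane (NaHCO3, CH2Cl2, rt) oxidises F3 to 17.

**Step 7 (Baeyer–Villiger on 10).** The 4-methoxy group is twisted out of conjugation by its two neighbours, so hydride migration to the carboxylic acid can compete. The fallback sets out from ester 8, skips 9–11 and comes back at phenol 12.
- MeMgBr (3 equiv, THF, 0 °C to rt) gives the tertiary benzylic alcohol F4.
- H2O2 with BF3·OEt2 in CH2Cl2 at 0 °C converts F4 into the cumyl-type hydroperoxide F5.
- F5 undergoes the benzylic hydroperoxide (Hock) rearrangement, in which only the aryl group migrates to oxygen, and collapses to 12.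

## Further compounds
F1 | step 12 | rac-trans-[2,4-bis(benzyloxy)-3-methoxy-6-(methoxymethoxy)phenyl][3-(2,3,4,5-tetramethoxyphenyl)oxiran-2-yl]methanone (one enantiomer drawn) | COCOc1cc(OCc2ccccc2)c(OC)c(OCc2ccccc2)c1C(=O)[C@@H]1O[C@H]1c1cc(OC)c(OC)c(OC)c1OC
F2 | step 12 | rac-3-[2,4-bis(benzyloxy)-3-methoxy-6-(methoxymethoxy)phenyl]-3-oxo-2-(2,3,4,5-tetramethoxyphenyl)propanal | COCOc1cc(OCc2ccccc2)c(OC)c(OCc2ccccc2)c1C(=O)C(C=O)c1cc(OC)c(OC)c(OC)c1OC
F3 | step 10 | rac-1-[2,4-bis(benzyloxy)-3-methoxy-6-(methoxymethoxy)phenyl]ethan-1-ol | COCOc1cc(OCc2ccccc2)c(OC)c(OCc2ccccc2)c1C(C)O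
F4 | step 7 | 2-[3,5-bis(benzyloxy)-4-methoxyphenyl]propan-2-ol | COc1c(OCc2ccccc2)cc(C(C)(C)O)cc1OCc1ccccc1
F5 | step 7 | 2-[3,5-bis(benzyloxy)-4-methoxyphenyl]propan-2-yl hydroperoxide | COc1c(OCc2ccccc2)cc(C(C)(C)OO)cc1OCc1ccccc1
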